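If two second end groups can meet each other instead of a first end group, the share of the charge that escapes that meeting matters, so that share was what I reckoned.

    first end groups + second end groups → links + by-product (k1 = 0.040 M⁻¹ s⁻¹)
    second end groups ⇌ dormant form (K2 = 18, k2 = 0.0014 s⁻¹)
    2 second end groups → self-condensation product (k3 = 0.029 M⁻¹ s⁻¹)

| flask | first end groups | second end groups | time | remark |
|---|---|---|---|---|
| spring | 0.059 M | 0.0619 M (fed, over 20.0 min) | 40 min | all but second end groups at the start; second end groups goes in evenly over 20.0 min, the run ends at 40 min |
| winter | 0.059 M | 0.0619 M |  | one stirred flow tank at steady state, fed with the mixture as stated, mean residence time 40 min |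
| noon | 0.059 M | 0.0619 M | 40 min | a tube with plug flow, the mixed feed as stated, residence time 40 min |
| autumn | 0.059 M | 0.0619 M | 40 min | a closed flask charged with all of it at once and left for 40 min |

- for a step with 2 of a species take k times the square, and two of it per event
- the stated concentrations are those of everything mixed, before any reaction; amounts are the same in each set-up
- the feed brings no volume worth counting
- run time (spring): 40 min

* the set-up with the highest amount of links at the outlet or at the end, in percent of the first end groups put in ("none" if the first two lie within 2 percentage points) (spring / winter / noon / autumn / none)
* amount of links at the outlet or at the end, in percent of the first end groups put in, spring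
* amount of links at the outlet or at the end, in percent of the first end groups put in, winter
* amount of links at the outlet or at the end, in percent of the first end groups put in, noon
* amount of links at the outlet or at the end, in percent of the first end groups put in, autumn

I held c(first end groups) at its charge. Second end groups then had a pseudo-first-order exit, a = 0.040 M⁻¹ s⁻¹ × c(first end groups) + 0.0014 s⁻¹ = 0.226 min⁻¹, against self-condensation. I compared the two by N = 2 × 0.029 M⁻¹ s⁻¹ × c(second end groups) / a.

In autumn, the closed flask, the rate integrated in closed form to φ = ln(1 + N)/N, with N taken at the charge: N = 0.955 and φ = 0.702. This φ is the share of second end groups leaving by the first-order exit. A plug in the noon tube is such a flask travelling, so I reckoned noon as autumn.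

In spring the feed brought 0.00310 M min⁻¹ and ran 20.0 min, longer than the 4.42 min of the exit, so I took a steady level, where φ = 1/(1 + N). Of the exit, I gave links the share 0.628 and counted the rest as dormant form.

| flask | c(second end groups) | N | φ | links |
|---|---|---|---|---|
| autumn | 0.0619 M | 0.955 | 0.702 | 46.2% |
| spring | 0.0116 M | 0.179 | 0.848 | 55.8% |

In the autumn row N stood near one, so self-condensation began level with the exit. In the spring row the lower level cut N, and φ rose. Reading the last column, spring led by 9.6 percentage points. Both link figures held c(first end groups) at its charge and left the way back from dormant form uncounted, so I took them as rough. I did not reckon winter.

The forecast named spring: spring 52%, winter 42%, noon 41%, autumn 41%. Its ground was that “feeding them slowly keeps their concentration low and favours links”. Its spring and autumn figures stood below mine.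

The simulation gave spring first: spring 49.7%, winter 42.1%, noon 42.5%, autumn 42.5%. The forecast held, and the lead of 7.2 points over noon stood clear of the margin of 2 points. In spring, c(second end groups) peaked at 0.0138 M. From φ, autumn's self-condensation product reckoned to 0.00922 M, and the flask held 0.00993 M.

Then I took noon with 0.025 M of second end groups: N fell to 0.386, φ came to 0.846, and links reckoned to 22.5%. The simulation gave 22.4%.

The numbers are invented; the rest is arithmetic.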